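**Retrosynthetic overview**

- Rings: A is the phenol ring (C1–OH, C2–O, C3/C5–Br); B is the central ring (C1–O to ring A, C2–O to ring C, C3/C4/C5–Br, C6–H); C is the outer ring (C1–O, C2–I, C4–Br). The strategy rests on the ring-C iodine at C2 lying ortho to the ether oxygen on C1, which is bonded to ring-B C2 between the C1 oxygen and the C3 bromine. An iodine(III) first carried on ring-B C2 can therefore bond to ring-C C2 and then pass ring B to the oxygen, remaining as the ring-C iodide.
- 16 ⇐ 14 (formyl to hydroxyl, Dakin-type) ⇐ 12 + 13 (SNAr, ring-A C2–O bond) ⇐ 10 (O-demethylation).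
- 10 ⇐ 6 + 7: ring-C C2–I bond and ring-B C2–O bond through an iodonium phenolate.
- 6 ⇐ 5 ⇐ 4 ⇐ 2 ⇐ 1 (iodine(III) oxidation, ortho-iodination, Sandmeyer bromination, dibromination).
- No ring is formed; the three benzene rings are bought and joined B–C first (step 5), then A–B (step 7).

Key step: step 5

Remark: the target has no stereocentre and no axis hindered enough to hold a configuration, so it is achiral and needs no stereocontrol. Compounds 1, 7 and 13 are taken as purchasable.

**Route**

Step 1
Reactants: 1 4-methoxyaniline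
Product: 2 2,6-dibromo-4-methoxyaniline
Conditions: NBS (2.05 equiv), MeCN, 0 °C → rt
Reagents that add atoms: N-bromosuccinimide, O=C1CCC(=O)N1Br
Why: Electrophilic aromatic bromination (SEAr): the amino group is the stronger activator and its para position is occupied by methoxy, so both bromines should enter ortho to nitrogen.

Step 2
Reactants: 2 2,6-dibromo-4-methoxyaniline
Product: 4 1,2,3-tribromo-5-methoxybenzene, via diazonium bromide 3 (not isolated)
Conditions: t-BuONO (1.5 equiv), CuBr2 (1.2 equiv), MeCN, 0 → 60 °C
Reagents that add atoms: copper(II) bromide, Br[Cu]Br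
Why: Sandmeyer bromination with non-aqueous diazotisation suits a weakly basic 2,6-dibromoaniline: the alkyl nitrite forms diazonium ion 3 and copper bromide transfers bromine to the aryl radical as nitrogen is lost.

Step 3
Reactants: 4 1,2,3-tribromo-5-methoxybenzene
Product: 5 1,2,3-tribromo-4-iodo-5-methoxybenzene
Conditions: NIS (1.05 equiv), CF3SO3H (0.3 equiv), CH2Cl2/CF3CO2H, 0 °C → rt
Reagents that add atoms: N-iodosuccinimide, O=C1CCC(=O)N1I
Why: Electrophilic aromatic iodination (SEAr) with acid-activated N-iodosuccinimide: the only two free ring carbons are equivalent by symmetry and lie ortho to methoxy, so one equivalent should give a single monoiodide, the second iodination being slower for steric reasons.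

Step 4
Reactants: 5 1,2,3-tribromo-4-iodo-5-methoxybenzene
Product: 6 (2,3,4-tribromo-6-methoxyphenyl)-λ3-iodanediyl diacetate
Conditions: CH3CO3H (ca. 35% in AcOH, 2.5 equiv), AcOH, 40 °C
Reagents that add atoms: peracetic acid, CC(=O)OO; acetic acid, CC(=O)O
Why: Peracid oxidation of an aryl iodide to the aryl-λ3-iodane with capture of acetate ligands, the standard preparation of (diacetoxyiodo)arenes; the ortho methoxy group offsets the electron-poor ring, and the C–Br and methyl ether groups are inert to the peracid.

Step 5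
Reactants: 6 (2,3,4-tribromo-6-methoxyphenyl)-λ3-iodanediyl diacetate (1.05 equiv); 7 4-bromophenol (1.0 equiv)
Product: 10 1,2,3-tribromo-4-(4-bromo-2-iodophenoxy)-5-methoxybenzene, via iodonium trifluoroacetate 8 (not isolated), via iodonium phenolate 9 (not isolated)
Conditions: CF3CO2H/CH2Cl2 (1:4), −20 °C → rt; evaporate; then K2CO3 (2 equiv), MeCN, 70 °C
Reagents that add atoms: none
Why: In the acid the diacetate exchanges to a cationic aryl-λ3-iodane that attacks 4-bromophenol at C2, the only activated carbon left because bromine blocks the para position, giving the (2-hydroxyaryl)(aryl)iodonium salt 8 (ring-C C2–I bond). Carbonate then forms iodonium phenolate 9, whose oxygen adds to the iodine-bearing ipso carbon of ring B through a five-membered spiro, Meisenheimer-like transition state while iodine leaves as the ring-C aryl iodide, a 1,4 iodine-to-oxygen aryl shift (ring-B C2–O bond). The closest known reaction type is the base-induced rearrangement of aryliodonium phenolates and 2-hydroxyaryl iodonium salts to 2-iodophenyl aryl ethers, a Smiles-like ligand coupling. No ring is closed and no stereocentre is formed. The step needs C–I bond formation to outrun two-electron oxidation of the phenol, which the para bromine and a cold, nucleophile-free acidic medium should favour. It also needs transfer of the ring-B aryl within the zwitterion, which the tethered phenoxide, the electron-poor doubly ortho-substituted ipso carbon and the absence of excess phenol secure.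

Step 6
Reactants: 10 1,2,3-tribromo-4-(4-bromo-2-iodophenoxy)-5-methoxybenzene
Product: 12 3,4,5-tribromo-2-(4-bromo-2-iodophenoxy)phenol, via aryloxydibromoborane 11 (not isolated)
Conditions: BBr3 (2 equiv), CH2Cl2, −78 °C → rt; then H2O
Reagents that add atoms: none
Why: Lewis acid-mediated cleavage of an aryl methyl ether with boron tribromide (bromide attacks the methyl group of the O–B adduct); the diaryl ether, aryl iodide and aryl bromides have no sp3 C–O bond and should be untouched.

Step 7
Reactants: 12 3,4,5-tribromo-2-(4-bromo-2-iodophenoxy)phenol; 13 3,5-dibromo-2-fluorobenzaldehyde (1.2 equiv)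
Product: 14 3,5-dibromo-2-[3,4,5-tribromo-2-(4-bromo-2-iodophenoxy)phenoxy]benzaldehyde
Conditions: K2CO3 (2 equiv), DMF, 90 °C
Reagents that add atoms: none
Why: Nucleophilic aromatic substitution (addition–elimination): the phenoxide of 12 displaces fluoride at the carbon ortho to the formyl group, the only halogen-bearing carbon of 13 that the formyl group activates by resonance, while the unactivated ring C should not undergo Smiles migration at this temperature.

Step 8
Reactants: 14 3,5-dibromo-2-[3,4,5-tribromo-2-(4-bromo-2-iodophenoxy)phenoxy]benzaldehyde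
Product: 16 bromoiesol B (3,5-dibromo-2-[3,4,5-tribromo-2-(4-bromo-2-iodophenoxy)phenoxy]phenol), via aryl formate 15 (not isolated)
Conditions: mCPBA (2 equiv), KH2PO4, CH2Cl2, rt → 40 °C; aq Na2S2O3 wash; then MeOH, HCl (cat.), rt
Reagents that add atoms: 3-chloroperoxybenzoic acid, O=C(OO)c1cccc(Cl)c1
Why: Baeyer–Villiger oxidation of an ortho-aryloxybenzaldehyde (Dakin-type): the oxygen-substituted aryl group migrates in the Criegee adduct to give formate 15, which mild acidic methanolysis cleaves to the phenol; buffered peracid without strong acid should leave the aryl iodide at the iodine(I) level, and the thiosulfate wash returns any iodine(III) formed.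

**Compound list**

1 | 4-methoxyaniline | COc1ccc(N)cc1 | starting material
2 | 2,6-dibromo-4-methoxyaniline | COc1cc(Br)c(N)c(Br)c1 | intermediate
3 | 2,6-dibromo-4-methoxybenzenediazonium bromide | COc1cc(Br)c([N+]#N)c(Br)c1.[Br-] | intermediate
4 | 1,2,3-tribromo-5-methoxybenzene | COc1cc(Br)c(Br)c(Br)c1 | intermediate
5 | 1,2,3-tribromo-4-iodo-5-methoxybenzene | COc1cc(Br)c(Br)c(Br)c1I | intermediate
6 | (2,3,4-tribromo-6-methoxyphenyl)-λ3-iodanediyl diacetate | COc1cc(Br)c(Br)c(Br)c1I(OC(C)=O)OC(C)=O | intermediate
7 | 4-bromophenol | Oc1ccc(Br)cc1 | starting material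
8 | (5-bromo-2-hydroxyphenyl)(2,3,4-tribromo-6-methoxyphenyl)iodonium trifluoroacetate | COc1cc(Br)c(Br)c(Br)c1[I+]c1cc(Br)ccc1O.[O-]C(=O)C(F)(F)F | intermediate
9 | 4-bromo-2-[(2,3,4-tribromo-6-methoxyphenyl)iodonio]phenolate | COc1cc(Br)c(Br)c(Br)c1[I+]c1cc(Br)ccc1[O-] | intermediate
10 | 1,2,3-tribromo-4-(4-bromo-2-iodophenoxy)-5-methoxybenzene | COc1cc(Br)c(Br)c(Br)c1Oc1ccc(Br)cc1I | intermediate
11 | dibromo[3,4,5-tribromo-2-(4-bromo-2-iodophenoxy)phenoxy]borane | BrB(Br)Oc1cc(Br)c(Br)c(Br)c1Oc1ccc(Br)cc1I | intermediate
12 | 3,4,5-tribromo-2-(4-bromo-2-iodophenoxy)phenol | Oc1cc(Br)c(Br)c(Br)c1Oc1ccc(Br)cc1I | intermediate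
13 | 3,5-dibromo-2-fluorobenzaldehyde | O=Cc1cc(Br)cc(Br)c1F | starting material
14 | 3,5-dibromo-2-[3,4,5-tribromo-2-(4-bromo-2-iodophenoxy)phenoxy]benzaldehyde | O=Cc1cc(Br)cc(Br)c1Oc1cc(Br)c(Br)c(Br)c1Oc1ccc(Br)cc1I | intermediate
15 | 3,5-dibromo-2-[3,4,5-tribromo-2-(4-bromo-2-iodophenoxy)phenoxy]phenyl formate | O=COc1cc(Br)cc(Br)c1Oc1cc(Br)c(Br)c(Br)c1Oc1ccc(Br)cc1I | intermediate
16 | bromoiesol B, 3,5-dibromo-2-[3,4,5-tribromo-2-(4-bromo-2-iodophenoxy)phenoxy]phenol | Oc1cc(Br)cc(Br)c1Oc1cc(Br)c(Br)c(Br)c1Oc1ccc(Br)cc1I | target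

**Step count**

Total steps: 8. Longest linear sequence: 8 steps (1 → 16); 7 and 13 enter as purchased reactants.

**Steps most likely to fail**

1. Step 5 (key step). Oxidation of the phenol through its oxygen (dearomatisation, oligomers) may outrun C–I bond formation, or the aryl shift may stall and give way to intermolecular arylation. The fallback sets out from 6 and keeps ring B as the aryl donor but makes the C–O bond between two molecules. Compound 6 would be condensed with 1,3,5-trimethoxybenzene (TsOH·H2O, MeCN, rt) to give (2,3,4-tribromo-6-methoxyphenyl)(2,4,6-trimethoxyphenyl)iodonium tosylate F1. Purchased 4-bromo-2-iodophenol would then be O-arylated with F1 (K2CO3, MeCN, 60 °C). The phenoxide should take the electron-poor ring-B aryl and leave the trimethoxyphenyl group on iodine, which returns the route at 10. In this variant the ring-C iodine is bought with the phenol.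

2. Step 8. Hydrogen may migrate instead of the aryl group in the Criegee adduct, because two meta bromines slow aryl migration, leading to over-oxidation at the formyl carbon; the peracid may also oxidise at the ring-C iodine. The fallback sets out from 12 and brings the ring-A oxygen in through nitrogen, with no oxidant. Purchased 2,4-dibromo-6-nitroaniline would be diazotised and chlorinated (t-BuONO, CuCl2, MeCN, 0 → 60 °C) through 2,4-dibromo-6-nitrobenzenediazonium chloride F2 to give 1,5-dibromo-2-chloro-3-nitrobenzene F3. SNAr of the phenoxide of 12 at the chlorine ortho to nitro (K2CO3, DMF, 80 °C) would give 1,2,3-tribromo-4-(4-bromo-2-iodophenoxy)-5-(2,4-dibromo-6-nitrophenoxy)benzene F4. Reduction (Fe, AcOH/EtOH, 60 °C) would give 3,5-dibromo-2-[3,4,5-tribromo-2-(4-bromo-2-iodophenoxy)phenoxy]aniline F5. Diazotisation (NaNO2, H2SO4, AcOH/H2O, 0 °C) to the arenediazonium hydrogensulfate F6 and hydrolysis in warm aqueous sulfuric acid containing copper(II) sulfate would return the route at 16.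

3. Step 4. Oxidation at an iodine flanked by methoxy and bromine on an electron-poor ring may be slow or incomplete, and the iodine(III) may be lost on isolation. The fallback sets out from 5 and reaches iodine(III) by halogen addition instead of oxygen transfer. Chlorine (CHCl3, 0 °C) would give dichloro(2,3,4-tribromo-6-methoxyphenyl)-λ3-iodane F7. Hydrolysis (aq NaOH, 0 °C) would give 1,2,3-tribromo-4-iodosyl-5-methoxybenzene F8. Dissolving F8 in glacial acetic acid would return the route at 6.

**Further compounds**

F1 | step 5 | (2,3,4-tribromo-6-methoxyphenyl)(2,4,6-trimethoxyphenyl)iodonium 4-methylbenzenesulfonate | COc1cc(OC)c([I+]c2c(OC)cc(Br)c(Br)c2Br)c(OC)c1.Cc1ccc(S(=O)(=O)[O-])cc1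
F2 | step 8 | 2,4-dibromo-6-nitrobenzenediazonium chloride | N#[N+]c1c(Br)cc(Br)cc1[N+](=O)[O-].[Cl-]
F3 | step 8 | 1,5-dibromo-2-chloro-3-nitrobenzene | O=[N+]([O-])c1cc(Br)cc(Br)c1Cl
F4 | step 8 | 1,2,3-tribromo-4-(4-bromo-2-iodophenoxy)-5-(2,4-dibromo-6-nitrophenoxy)benzene | O=[N+]([O-])c1cc(Br)cc(Br)c1Oc1cc(Br)c(Br)c(Br)c1Oc1ccc(Br)cc1I
F5 | step 8 | 3,5-dibromo-2-[3,4,5-tribromo-2-(4-bromo-2-iodophenoxy)phenoxy]aniline | Nc1cc(Br)cc(Br)c1Oc1cc(Br)c(Br)c(Br)c1Oc1ccc(Br)cc1I
F6 | step 8 | 3,5-dibromo-2-[3,4,5-tribromo-2-(4-bromo-2-iodophenoxy)phenoxy]benzenediazonium hydrogensulfate | N#[N+]c1cc(Br)cc(Br)c1Oc1cc(Br)c(Br)c(Br)c1Oc1ccc(Br)cc1I.OS(=O)(=O)[O-]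
F7 | step 4 | dichloro(2,3,4-tribromo-6-methoxyphenyl)-λ3-iodane | COc1cc(Br)c(Br)c(Br)c1I(Cl)Cl
F8 | step 4 | 1,2,3-tribromo-4-iodosyl-5-methoxybenzene | COc1cc(Br)c(Br)c(Br)c1I=O
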